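Forget 80.0 % of target, the most the charges allow: this flask cannot reach it, as the first bound below shows.

    solid substrate ⇌ dissolved substrate, rate k1*(cs1 - [dissolved substrate]) while solid is left; crystals form when [dissolved substrate] > cs1 (cs1 = 3.5 mM, k1 = 0.069 s⁻¹)
    dissolved substrate + coupling partner ⇌ target (K2 = 50 L mol⁻¹, k2 = 2.3 L mol⁻¹ s⁻¹)
    coupling partner → side product (k3 = 0.011 s⁻¹)

solid substrate 10 mM; coupling partner 0.800 equiv; time 50 s

* the target standing at 50 s, as a percentage of the solid substrate charged
* concentration of dissolved substrate in solution at 50 s, in percent of saturation

**Saturation ratio.** Multiply 50 L mol⁻¹ by 3.5 mM to get 0.175, the saturation ratio: target per coupling partner at equilibrium over a saturated solution.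

**Bound above.** Since [dissolved substrate] stays at or below saturation and [coupling partner] below its charge, target cannot pass 14.0 % of the solid charged, less than the charges allow. Now tighten. Target goes back with the constant 0.0460 s⁻¹, while step 3 and net coupling thin the partner at 0.011 s⁻¹ or faster. Grant instant saturation, and 50 s gives 8.77 %.

**Bound below.** Take the worst case from 25.0 s on, with target starting from nothing. Let [dissolved substrate] be no lower than 2.45 mM. Let [coupling partner] be no lower than 3.09 mM, its pseudo-first-order decay over a saturated solution. Relaxation then gives 2.59 %.

**The forecast.** It gives 6.3 % and 93.5 %, judging the target “nearly at quasi-equilibrium by 50 s”. Its yield lies inside my bracket.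

**The flask.** The simulation gives 6.29 % and 93.5 %, inside the bracket too. Target in this flask stands low in part because the low solubility and the backward run act together: remove the backward run and 13.4 % stands, remove the solubility limit and 16.6 % stands. Apply the ratio to the 52 % of partner left in this flask: it gives 7.28 %, against the 6.29 % found.

**Second flask.** Charge 1.40 equiv of partner instead. With 52 % of it left, the ratio gives 12.7 %; the neighbour flask computes to 10.6 %.

The numbers come from no measurement; the run is a simulation.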